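(The earlier runs and the new flask were computed for an exercise; the scatter is artificial.)

Our closed, stirred vessel takes the same substrate, partner and reagent each time, and the flasks differ in their protic impurity.

| flask | substrate | partner | reagent | protic impurity | remark | time |
|---|---|---|---|---|---|---|
| dawn | 0.19 M | 0.209 M | 0.285 M | 1.6 mM | run made earlier |  |
| midnight | 0.19 M | 0.209 M | 0.285 M | 8.6 mM | run made earlier |  |
| west | 0.19 M | 0.209 M | 0.285 M | 2.00 mM |  | 80 min |
| north-west | 0.19 M | 0.209 M | 0.285 M | 3.00 mM |  | 80 min |
| north-east | 0.19 M | 0.209 M | 0.285 M | 4.00 mM |  | 80 min |
| east | 0.19 M | 0.209 M | 0.285 M | 6.00 mM |  | 80 min |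
| south | 0.19 M | 0.209 M | 0.285 M | 10.0 mM |  | 80 min |

| run | time / min | product / % | substrate / % |
|---|---|---|---|
| dawn | 8.00 | 0.4 | 62.0 |
| dawn | 20.0 | 1.6 | 39.2 |
| dawn | 40.0 | 7.9 | 24.4 |
| dawn | 60.0 | 14.1 | 19.9 |
| midnight | 15.0 | 2.6 | 45.6 |
| midnight | 30.0 | 5.8 | 31.3 |
| midnight | 40.0 | 7.2 | 25.1 |
| midnight | 60.0 | 13.3 | 22.8 |

(scatter of a reading: 1 percentage point)

- amount of product at the end, in percent of the substrate charged for west, north-west, north-east, east, south, in this order
- how that number moves from the first to the last of them (hardly changes / falls, then rises / rises, then falls / falls all the way / rises all the way)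

- "hardly changes" means that all values lie within two and a half points (for a concentration: within two and a half percent of the largest)

Watch the balance first: at 60.0 min in the dawn run, 66.0 % of the charge shows up as neither substrate nor product, so material is waiting somewhere unseen.

The impurity can matter by destroying reagent, so we fold the question into one ratio. The impurity charge over the reagent charge is 3.51 % for south; we call it the impurity tax, the share of the reagent the impurity can claim if they react one for one. From west to south the tax climbs by 2.81 % of the reagent charge. If product follows reagent in proportion, then on the 14.1 % that the dawn run reached, our own reckoning gives a slip of 0.4 percentage points, smaller than the scatter of one reading. So we commit to a flat row, though the tax does not give its height.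

Is one number enough? The dawn tax is 0.561 % and the midnight tax 3.02 %. Their product readings at 60.0 min differ by 0.8 points, less than the 1.4 points expected for the difference of two readings, so this pair of readings does not fault it.

The forecast gives 20 % for west and 20 % for south and calls the row hardly changes, since “No impurity effect shows across a fivefold span”.

The flasks give 19.5 % in west and 18.8 % in south, a slip of 0.7 points against our 0.4 points, which was reckoned on the dawn reading at 60.0 min, so the row hardly changes.

    substrate + reagent → open intermediate (k = 0.00465 L mol⁻¹ s⁻¹)
    reagent + partner → second intermediate (k = 0.00180 L mol⁻¹ s⁻¹)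
    open intermediate + second intermediate → product (k = 0.00106 L mol⁻¹ s⁻¹)
    reagent + protic impurity → quenched reagent (k = 0.00882 L mol⁻¹ s⁻¹)

The tax comes due: quenched reagent at 80.0 min in south is 3.37 % of the reagent charge against a tax of 3.51 %, and in west 0.677 % against 0.702 %. What the flask has and the tax lacks is a waiting pool: west still holds 63.4 % of the substrate charged as open intermediate at 80.0 min. Part of what keeps the row this low is the using up of reagent, acting together with the length of the run: west gives 37.5 % of product with reagent held at its charge, and 59.4 % when run to 800 min.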